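**Assumption:** (+)-limonene oxide (4R, cis/trans mixture) and (S)-5-(hydroxymethyl)furan-2(5H)-one are taken as commercial. A one-flask sequence with no isolated intermediate is counted as one step. C-numbering is spongian-type (C8 quaternary, C9/C5 ring fusion, C10 methylidene carbon, C13–C16 in the bicyclic acetal).

## Retrosynthetic overview

1. Aplyviolene ⇐ acetylation and acetal/δ-lactone closure of a C15/C16 dialdehyde C11 acid, obtained from lactone acid 13 by lactone→lactol reduction and excision of the CH2OH carbon on C15.
2. 13 ⇐ methylenation of keto acid 12; 12 ⇐ one light-driven cascade joining aldehyde 6 and butenolide acid 11: acyl-radical 7-exo closure (C9–C10), then intermolecular Giese addition (C8–C14).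
3. 6 ⇐ (R)-limonene oxide: ring contraction, decarbonylation, HAT-Giese (C4 quaternary), one-carbon homologation. Only C5 is carried from limonene.
4. 11 ⇐ (S)-5-(hydroxymethyl)furanone: its C15 stereocentre steers C14 (and through it C13), then loses its CH2OH carbon.
5. Ring order: cyclopentene (from limonene) → cycloheptanone (cascade) → γ-lactone (from the furanone) → 2,7-dioxabicyclo[3.2.1]octanone (last).

## Route

**Step 1**
Reactants: 1, (+)-limonene oxide (4R, cis/trans)
Product: 2, (3R)-6-oxo-3-(prop-1-en-2-yl)heptanal
Conditions: H5IO6, THF/H2O, 0 °C → rt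
Reagents that add atoms: water, O
Why: Epoxide hydrolysis and periodate glycol cleavage open the ring from either epoxide diastereomer; the C4 stereocentre of limonene is untouched.

**Step 2**
Reactants: 2
Product: 3, (5S)-2-methyl-5-(prop-1-en-2-yl)cyclopent-1-ene-1-carbaldehyde
Conditions: piperidine (cat.), AcOH (cat.), PhH, 80 °C, Dean–Stark
Reagents that add atoms: none
Why: Enamine-mediated intramolecular aldol condensation (aldehyde α-carbon onto the methyl ketone) gives the cyclopentene enal; the stereocentre is not involved.

**Step 3**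
Reactants: 3
Product: 4, (3R)-1-methyl-3-(prop-1-en-2-yl)cyclopent-1-ene
Conditions: RhCl(PPh3)3 (1.05 equiv), PhCN, 130 °C; product distilled out
Reagents that add atoms: none
Why: Tsuji–Wilkinson decarbonylation of an enal replaces CHO by H with retention of alkene position, fixing the C8=C9 regiochemistry needed later.

**Step 4**
Reactants: 4
Product: 5, 4-methyl-4-[(1R)-3-methylcyclopent-2-en-1-yl]pentanal
Conditions: acrolein (3 equiv), Fe(acac)3, PhSiH3, EtOH/(CH2OH)2, 60 °C
Reagents that add atoms: acrolein, C=CC=O
Why: Metal-hydride HAT to the 1,1-disubstituted alkene (faster than to the trisubstituted ring alkene, as with limonene) gives the tertiary C4 radical, which undergoes Giese addition to build the gem-dimethyl quaternary carbon; no new stereocentre.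

**Step 5**
Reactants: 5
Product: 6, 5-methyl-5-[(1R)-3-methylcyclopent-2-en-1-yl]hexanal
Conditions: Ph3P(CH2OMe)Cl, KOtBu, THF, 0 °C; then 2 M HCl, THF, rt (one flask)
Reagents that add atoms: (methoxymethyl)triphenylphosphonium chloride, COC[P+](c1ccccc1)(c1ccccc1)c1ccccc1.[Cl-] (the CH carbon); water, O
Why: Wittig methoxymethylenation and enol-ether hydrolysis is a standard one-carbon aldehyde homologation; dilute aqueous acid does not move the trisubstituted alkene.

**Step 6**
Reactants: 7, (S)-5-(hydroxymethyl)furan-2(5H)-one
Product: 8, [(2S)-5-oxo-2,5-dihydrofuran-2-yl]methyl acetate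
Conditions: Ac2O, pyridine, DMAP (cat.), CH2Cl2, 0 °C → rt
Reagents that add atoms: acetic anhydride, CC(=O)OC(C)=O
Why: Simple acylation; the acetate deactivates the CH2–O hydrogens toward HAT in step 10 and is removed for free in step 12.

**Step 7**
Reactants: 8
Product: 9, [(2S)-4-bromo-5-oxo-2,5-dihydrofuran-2-yl]methyl acetate
Conditions: Br2, CH2Cl2, 0 °C; then pyridine, 0 °C → rt
Reagents that add atoms: bromine, BrBr
Why: Bromine addition and dehydrobromination gives the α-bromobutenolide; the weak base avoids γ-deprotonation and acetate loss.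

**Step 8**
Reactants: 9
Product: 10, tert-butyl 2-[(5S)-5-(acetoxymethyl)-2-oxo-2,5-dihydrofuran-3-yl]acetate
Conditions: BrZnCH2CO2tBu, Pd2(dba)3 (2.5 mol%), XPhos (10 mol%), THF, 45 °C
Reagents that add atoms: Reformatsky reagent from tert-butyl bromoacetate, CC(C)(C)OC(=O)C[Zn]Br
Why: Negishi-type coupling of a zinc ester enolate with an electron-poor vinyl bromide; the neutral conditions keep the ring alkene endocyclic.

**Step 9**
Reactants: 10
Product: 11, 2-[(5S)-5-(acetoxymethyl)-2-oxo-2,5-dihydrofuran-3-yl]acetic acid
Conditions: TFA/CH2Cl2 (1:4), 0 °C → rt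
Reagents that add atoms: none
Why: Acidolysis of the tert-butyl ester is done here, before any acid-sensitive 1,1-disubstituted alkene exists.

**Step 10**
Reactants: 6; 11 (1.3 equiv, added in portions)
Product: 12, 2-[(3R,4R,5S)-5-(acetoxymethyl)-2-oxo-4-[(1S,3aR,8aR)-1,4,4-trimethyl-8-oxodecahydroazulen-1-yl]oxolan-3-yl]acetic acid (cis-fused ring system; C8–C14 bond anti to the seven-membered ring; C14 substituent trans to CH2OAc and cis to CH2CO2H)
Conditions: (nBu4N)4[W10O32] (2–4 mol%), MeCN (0.02 M in 6), 390 nm LEDs, 25 °C, Ar
Reagents that add atoms: none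
Why: Proposed new method: excited decatungstate abstracts the aldehyde hydrogen of 6; the acyl radical closes 7-exo-trig onto C9 of the cyclopentene (cis fusion enforced by the C5 tether, helped by the gem-dimethyl group), and the resulting tertiary C8 radical adds through its convex face to the β-carbon of 11 anti to the C15 substituent; the lactone α-radical then takes hydrogen back from reduced decatungstate anti to the bulky C14 group, setting C13. Closest known reactions are decatungstate hydroacylation of electron-poor alkenes with aldehydes, acyl-radical cyclisation of alkenals (citronellal to menthone), and tertiary-radical Giese additions to 5-substituted butenolides.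

**Step 11**
Reactants: 12
Product: 13, 2-[(3R,4R,5S)-5-(acetoxymethyl)-2-oxo-4-[(1R,3aR,8aS)-1,4,4-trimethyl-8-methylidenedecahydroazulen-1-yl]oxolan-3-yl]acetic acid
Conditions: Zn, CH2Br2, TiCl4 (pre-formed, excess), THF/CH2Cl2, 0 °C → rt
Reagents that add atoms: dibromomethane, BrCBr (the CH2)
Why: Lombardo methylenation is non-basic, so the epimerisable C9 and C13 centres survive, and it is selective for ketones over lactone, acetate and free acid.

**Step 12**
Reactants: 13
Product: 14, 2-[(3R,4R,5S)-2-hydroxy-5-(hydroxymethyl)-4-[(1R,3aR,8aS)-1,4,4-trimethyl-8-methylidenedecahydroazulen-1-yl]oxolan-3-yl]acetic acid (lactol, anomer mixture)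
Conditions: DIBAL-H (4.5 equiv), CH2Cl2, −78 °C; Rochelle salt, kept at pH ≥ 7
Reagents that add atoms: none
Why: At −78 °C DIBAL reduces the γ-lactone to the lactol and cleaves the acetate, while the aluminium carboxylate is inert; no stereocentre is touched.

**Step 13**
Reactants: 14
Product: 15, (1S,5R,6R,8R)-6-hydroxy-8-[(1R,3aR,8aS)-1,4,4-trimethyl-8-methylidenedecahydroazulen-1-yl]-2,7-dioxabicyclo[3.2.1]octan-3-one
Conditions: NaIO4, THF/pH 7 buffer, 0 °C → rt; then 1 M HCl to pH 2, rt (one flask)
Reagents that add atoms: none (periodate removes the CH2OH carbon as formaldehyde)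
Why: Periodate cleaves the C15–CH2OH glycol through the ring-opened lactol to the C15/C16 dialdehyde acid, which on acidification closes to the bridged δ-lactone lactol; the new C15 acetal configuration is dictated by the bicycle, and the alternative [3.3.0] closure would put the bulky group on a concave face.

**Step 14**
Reactants: 15
Product: 16, aplyviolene, [(1S,5R,6S,8R)-3-oxo-8-[(1R,3aR,8aS)-1,4,4-trimethyl-8-methylidenedecahydroazulen-1-yl]-2,7-dioxabicyclo[3.2.1]octan-6-yl] acetate
Conditions: Ac2O, pyridine, DMAP (cat.), CH2Cl2, 0 °C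
Reagents that add atoms: acetic anhydride, CC(=O)OC(C)=O
Why: The equilibrating lactol is acylated from the open exo face, away from the lactone bridge, giving the natural C16 acetate.

## Compound list

1 | (+)-limonene oxide, (4R), cis/trans mixture | CC12OC1C[C@@H](CC2)C(C)=C | starting material
2 | (3R)-6-oxo-3-(prop-1-en-2-yl)heptanal | O=CC[C@@H](CCC(C)=O)C(C)=C | intermediate
3 | (5S)-2-methyl-5-(prop-1-en-2-yl)cyclopent-1-ene-1-carbaldehyde | O=CC1=C(C)CC[C@H]1C(C)=C | intermediate
4 | (3R)-1-methyl-3-(prop-1-en-2-yl)cyclopent-1-ene | CC1=C[C@H](C(C)=C)CC1 | intermediate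
5 | 4-methyl-4-[(1R)-3-methylcyclopent-2-en-1-yl]pentanal | O=CCCC(C)(C)[C@H]1C=C(C)CC1 | intermediate
6 | 5-methyl-5-[(1R)-3-methylcyclopent-2-en-1-yl]hexanal | O=CCCCC(C)(C)[C@H]1C=C(C)CC1 | intermediate
7 | (S)-5-(hydroxymethyl)furan-2(5H)-one | O=C1C=C[C@@H](CO)O1 | starting material
8 | [(2S)-5-oxo-2,5-dihydrofuran-2-yl]methyl acetate | CC(=O)OC[C@@H]1C=CC(=O)O1 | intermediate
9 | [(2S)-4-bromo-5-oxo-2,5-dihydrofuran-2-yl]methyl acetate | CC(=O)OC[C@@H]1C=C(Br)C(=O)O1 | intermediate
10 | tert-butyl 2-[(5S)-5-(acetoxymethyl)-2-oxo-2,5-dihydrofuran-3-yl]acetate | CC(=O)OC[C@@H]1C=C(CC(=O)OC(C)(C)C)C(=O)O1 | intermediate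
11 | 2-[(5S)-5-(acetoxymethyl)-2-oxo-2,5-dihydrofuran-3-yl]acetic acid | CC(=O)OC[C@@H]1C=C(CC(O)=O)C(=O)O1 | intermediate
12 | keto lactone acid (name in step 10) | O=C1CCCC(C)(C)[C@@H]2CC[C@@](C)([C@@H]3[C@@H](COC(C)=O)OC(=O)[C@@H]3CC(O)=O)[C@H]12 | intermediate
13 | methylidene lactone acid (name in step 11) | C=C1CCCC(C)(C)[C@@H]2CC[C@@](C)([C@@H]3[C@@H](COC(C)=O)OC(=O)[C@@H]3CC(O)=O)[C@H]12 | intermediate
14 | lactol diol acid (name in step 12) | C=C1CCCC(C)(C)[C@@H]2CC[C@@](C)([C@@H]3[C@@H](CO)OC(O)[C@@H]3CC(O)=O)[C@H]12 | intermediate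
15 | 16-deacetyl aplyviolene (name in step 13) | C=C1CCCC(C)(C)[C@@H]2CC[C@@](C)([C@@H]3[C@@H]4OC(=O)C[C@H]3[C@H](O)O4)[C@H]12 | intermediate
16 | aplyviolene | C=C1CCCC(C)(C)[C@@H]2CC[C@@](C)([C@@H]3[C@@H]4OC(=O)C[C@H]3[C@H](OC(C)=O)O4)[C@H]12 | target

## Step count and risks

Total steps: 14. Longest linear sequence: 10 (steps 1–5, 10–14).

Three steps most likely to fail:

1. **Step 10 (proposed new cascade).** The acyl radical may add directly to 11 before cyclising, the C8 radical may be reduced before it is trapped, or decatungstate may abstract allylic hydrogens.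
   Fallback (known chemistry): cyclise 6 by a Me2AlCl carbonyl-ene reaction to the cis-fused C10 alcohol with the alkene moved to C7=C8 or C8=CH2. Protect C10–OH, then Mukaiyama hydration to the C8 tertiary alcohol. Convert it to the caesium oxalate and run an Ir-photoredox (blue LED) tertiary-radical Giese addition to 10. Finish with C10 oxidation and methylenation.

2. **Step 3 (with step 4).** Rh-hydride alkene migration in the volatile 1,4-diene would erase C5, and step 4 depends on HAT discriminating the two alkenes.
   Fallback: drop the limonene ring contraction. Ring-closing metathesis of (S)-linalool gives (S)-1-methylcyclopent-2-en-1-ol; Ireland–Claisen rearrangement of its isobutyrate transfers chirality to C5 and fixes the alkene position; decarboxylative photoredox Giese addition of the resulting tertiary acid to acrolein gives 5.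

3. **Step 13.** Cleavage needs the lactol to ring-open, C13 can epimerise at the dialdehyde stage, and closure could give the [3.3.0] isomer.
   Fallback: unmask C15 at the lactone stage instead. On the tert-butyl ester series with free CH2OH, hypoiodite alkoxy-radical β-fragmentation (PhI(OAc)2, I2, visible light, MeOH) gives the C15 methoxy acetal. DIBAL reduction and acid-mediated transacetalisation/lactonisation then follow, as for known 5-alkoxybutanolide intermediates.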